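**Plan**

- Retrosynthesis (benzofuran numbering O1, C2, C3, C3a, C4–C7, C7a): the carbocycle is opened at C4=C5 (ring-closing metathesis) and at C6–C7 (syn aldol; acrolein supplies C5 and C6). The C7–acyl bond (γ-acylation), the methoxyvinyl group at C4 (ester methylenation) and the two methyls of CMe2OH (Grignard) are then removed, and last O1–C2 and C2–C3 are cut.
- Enabling feature: ring O1–C2–C3–C3a=C7a is a trans-2,3-disubstituted dihydrofuran whose C3a=C7a enol ether is the O-alkylated enol of a 1,3-dicarbonyl unit (C7a ketone carbon, C4 ester carbon, C3 arylidene carbon). C2 can therefore be delivered as a one-carbon ylide to an arylidene acetoacetate.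
- Forward order: dihydrofuran ring first, then CMe2OH at C2, the acyl chain at C7, the methoxyvinyl group at C4, the aldol at C7/C6, and the six-membered ring last.
- Stereochemistry: C3 from the cinchona ammonium ylide, C2 trans to it by anti displacement (also the more stable isomer); C6 and C7 together from a Z enol diisopinocampheylborinate (syn, reagent control).
- Protecting groups: the phenol is a TIPS ether throughout. The arene carries Br in place of CO2Me until MeMgBr and Cp2TiMe2 have been used, since both would attack a benzoate; Br is then exchanged for CO2Me at a stage that holds no carbonyl group.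

Key step: step 3

Assumption: O-methylquinidine is taken to give the (2R,3R) series in step 3 and (−)-Ipc2BOTf to direct attack on the Si face of acrolein in step 11; if either sense is opposite, O-methylquinine or (+)-Ipc2BOTf is used in the same step.

**Route**

Step 1
Reactants: 1 5-bromo-2-hydroxybenzaldehyde
Product: 2 5-bromo-2-[(triisopropylsilyl)oxy]benzaldehyde
Conditions: iPr3SiCl, imidazole, DMF, 25 °C
Reagents that add atoms: chlorotriisopropylsilane, CC(C)[Si](Cl)(C(C)C)C(C)C
Why: Standard O-silylation of a phenol; the free ortho-hydroxyl would otherwise close onto the Knoevenagel product to give a coumarin, and the bulky aryl TIPS ether should survive the carbonate, Grignard and amide-base steps that follow.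

Step 2
Reactants: 2 5-bromo-2-[(triisopropylsilyl)oxy]benzaldehyde; 3 methyl acetoacetate
Product: 4 methyl (2Z)-2-acetyl-3-{5-bromo-2-[(triisopropylsilyl)oxy]phenyl}prop-2-enoate
Conditions: piperidine (10 mol%), AcOH (10 mol%), toluene, 4 Å sieves, 25 °C
Reagents that add atoms: none
Why: Knoevenagel condensation of an aromatic aldehyde with a β-keto ester under piperidinium acetate catalysis; the Z isomer (aryl cis to the ester) is expected to predominate, and any E isomer can be carried on because the alkene geometry is lost in step 3.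

Step 3
Reactants: 4 methyl (2Z)-2-acetyl-3-{5-bromo-2-[(triisopropylsilyl)oxy]phenyl}prop-2-enoate; 5 methyl bromoacetate
Product: 6 dimethyl (2R,3R)-3-{5-bromo-2-[(triisopropylsilyl)oxy]phenyl}-5-methyl-2,3-dihydrofuran-2,4-dicarboxylate
Conditions: O-methylquinidine (20 mol%), Cs2CO3 (1.3 equiv), MeCN, 25 °C
Reagents that add atoms: none
Why: The quinuclidine nitrogen of the alkaloid is alkylated by 5 and Cs2CO3 deprotonates the salt to an ester-stabilised ammonium ylide, which adds in conjugate fashion to the arylidene carbon of 4 (C2–C3 bond); the acetoacetate enolate so formed displaces the ammonium group through its ketone oxygen (O1–C2 bond) and returns the amine, a formal [4+1] annulation of the known pyridinium/ammonium-ylide type that gives trans-2,3-dihydrofurans from alkylidene 1,3-dicarbonyls. The only ring formed, the dihydrofuran, closes by 5-exo-tet SN2 O-alkylation. C3 is fixed in the conjugate addition, where the alkaloid framework of the ylide shields one face of the acceptor. C2 ends trans to the aryl group because displacement needs the enolate oxygen anti to the leaving nitrogen in the less crowded betaine rotamer, and the C2–H, α to an ester, can equilibrate to the more stable trans isomer under carbonate. The step needs closure through oxygen rather than carbon and through the ketone rather than the ester oxygen: the delocalised enolate alkylates on the more nucleophilic ketone oxygen to give the conjugated β-alkoxyacrylate, and any donor–acceptor cyclopropane from C-closure would ring-expand to the same dihydrofuran.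

Step 4
Reactants: 6 dimethyl (2R,3R)-3-{5-bromo-2-[(triisopropylsilyl)oxy]phenyl}-5-methyl-2,3-dihydrofuran-2,4-dicarboxylate
Product: 8 methyl (4R,5R)-4-{5-bromo-2-[(triisopropylsilyl)oxy]phenyl}-5-(2-hydroxypropan-2-yl)-2-methyl-4,5-dihydrofuran-3-carboxylate, via methyl ketone 7 (not isolated)
Conditions: MeMgBr (3 equiv), THF, −78 → −20 °C; aq. NH4Cl
Reagents that add atoms: methylmagnesium bromide, C[Mg]Br
Why: Double Grignard addition to the saturated, α-alkoxy-activated ester at C2; the other ester is a hindered β-alkoxyacrylate (vinylogous carbonate) and should be left at low temperature, the aryl bromide is inert, and no benzoate is present to compete.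

Step 5
Reactants: 9 3-phenylpropanoyl chloride; 10 N,O-dimethylhydroxylamine hydrochloride
Product: 11 N-methoxy-N-methyl-3-phenylpropanamide
Conditions: pyridine, CH2Cl2, 0 → 25 °C
Reagents that add atoms: none
Why: Routine acylation of the hydroxylamine by an acid chloride to give the Weinreb amide.

Step 6
Reactants: 8 methyl (4R,5R)-4-{5-bromo-2-[(triisopropylsilyl)oxy]phenyl}-5-(2-hydroxypropan-2-yl)-2-methyl-4,5-dihydrofuran-3-carboxylate; 11 N-methoxy-N-methyl-3-phenylpropanamide
Product: 14 methyl (4R,5R)-4-{5-bromo-2-[(triisopropylsilyl)oxy]phenyl}-5-(2-hydroxypropan-2-yl)-2-(2-oxo-4-phenylbutyl)-4,5-dihydrofuran-3-carboxylate, via dilithium dienolate 12 (not isolated), via lithium hemiaminal adduct 13 (not isolated)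
Conditions: LiN(iPr)2 (2.3 equiv), THF, −78 °C; 11, −78 → −30 °C; aq. NH4Cl, −30 °C
Reagents that add atoms: none
Why: Vinylogous Claisen-type acylation: after the alkoxide forms, the second equivalent of base removes a proton from the methyl group γ to the ester, and the dienolate attacks the Weinreb amide at that carbon because the α-carbon is fully substituted; the chelated tetrahedral adduct holds back the ketone until the quench, so neither over-addition nor base-induced closure of the keto enolate onto the cis ester (2-pyranone formation) can take place.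

Step 7
Reactants: 14 methyl (4R,5R)-4-{5-bromo-2-[(triisopropylsilyl)oxy]phenyl}-5-(2-hydroxypropan-2-yl)-2-(2-oxo-4-phenylbutyl)-4,5-dihydrofuran-3-carboxylate
Product: 15 methyl (4R,5R)-4-{5-bromo-2-[(triisopropylsilyl)oxy]phenyl}-2-[4-phenyl-2-(triethylsilyloxy)but-1-en-1-yl]-5-[2-(triethylsilyloxy)propan-2-yl]-4,5-dihydrofuran-3-carboxylate
Conditions: Et3SiOTf (3 equiv), Et3N, CH2Cl2, −78 → 0 °C
Reagents that add atoms: triethylsilyl trifluoromethanesulfonate, CC[Si](CC)(CC)OS(=O)(=O)C(F)(F)F
Why: Soft enolisation and O-silylation: the methylene between the ketone and the vinylogous ester is by far the most acidic site, so the ketone is masked as a conjugated silyl dienol ether (geometry immaterial, presumably Z) while the same reagent caps the tertiary alcohol, and trapping at −78 °C forestalls cyclisation of the enol onto the ester.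

Step 8
Reactants: 15 methyl (4R,5R)-4-{5-bromo-2-[(triisopropylsilyl)oxy]phenyl}-2-[4-phenyl-2-(triethylsilyloxy)but-1-en-1-yl]-5-[2-(triethylsilyloxy)propan-2-yl]-4,5-dihydrofuran-3-carboxylate
Product: 16 (2R,3R)-3-{5-bromo-2-[(triisopropylsilyl)oxy]phenyl}-4-(1-methoxyethenyl)-5-[4-phenyl-2-(triethylsilyloxy)but-1-en-1-yl]-2-[2-(triethylsilyloxy)propan-2-yl]-2,3-dihydrofuran
Conditions: Cp2TiMe2 (3 equiv), toluene/THF, 65 °C, dark
Reagents that add atoms: dimethyltitanocene, C[Ti](C)(C1C=CC=C1)C1C=CC=C1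
Why: Petasis methylenation of an ester to a methyl enol ether; the ester is the only C=O left in the molecule, the reagent is neutral and not Lewis acidic so the silyl ethers and the silyl dienol ether should survive, and the aryl bromide is inert.

Step 9
Reactants: 16 (2R,3R)-3-{5-bromo-2-[(triisopropylsilyl)oxy]phenyl}-4-(1-methoxyethenyl)-5-[4-phenyl-2-(triethylsilyloxy)but-1-en-1-yl]-2-[2-(triethylsilyloxy)propan-2-yl]-2,3-dihydrofuran
Product: 18 methyl 3-{(2R,3R)-4-(1-methoxyethenyl)-5-[4-phenyl-2-(triethylsilyloxy)but-1-en-1-yl]-2-[2-(triethylsilyloxy)propan-2-yl]-2,3-dihydrofuran-3-yl}-4-[(triisopropylsilyl)oxy]benzoate, via aryllithium 17 (not isolated)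
Conditions: t-BuLi (2.1 equiv), THF, −78 °C; then into ClCO2Me (3 equiv), −78 °C
Reagents that add atoms: methyl chloroformate, COC(Cl)=O
Why: Bromine–lithium exchange followed by acylation with a chloroformate; 16 holds no electrophilic or acidic group, the exchange is far faster than any deprotonation at −78 °C, and inverse addition to excess chloroformate prevents a second attack on the new ester.

Step 10
Reactants: 18 methyl 3-{(2R,3R)-4-(1-methoxyethenyl)-5-[4-phenyl-2-(triethylsilyloxy)but-1-en-1-yl]-2-[2-(triethylsilyloxy)propan-2-yl]-2,3-dihydrofuran-3-yl}-4-[(triisopropylsilyl)oxy]benzoate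
Product: 19 methyl 3-{(2R,3R)-4-(1-methoxyethenyl)-5-(2-oxo-4-phenylbutyl)-2-[2-(triethylsilyloxy)propan-2-yl]-2,3-dihydrofuran-3-yl}-4-[(triisopropylsilyl)oxy]benzoate
Conditions: Bu4NF (1.05 equiv), AcOH (1.5 equiv), THF, −78 °C; pH 7 buffer; used at once
Reagents that add atoms: none
Why: Fluoride cleavage of a silyl enol ether, which at −78 °C should be much faster than attack on the hindered aryl TIPS ether or the tertiary alkyl silyl ether; acetic acid protonates the enolate at the α-carbon to give the β,γ-unsaturated ketone without letting it equilibrate into conjugation.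

Step 11
Reactants: 19 methyl 3-{(2R,3R)-4-(1-methoxyethenyl)-5-(2-oxo-4-phenylbutyl)-2-[2-(triethylsilyloxy)propan-2-yl]-2,3-dihydrofuran-3-yl}-4-[(triisopropylsilyl)oxy]benzoate; 20 acrolein
Product: 22 methyl 3-{(2R,3R)-5-[(3R,4R)-3-hydroxy-5-oxo-7-phenylhept-1-en-4-yl]-4-(1-methoxyethenyl)-2-[2-(triethylsilyloxy)propan-2-yl]-2,3-dihydrofuran-3-yl}-4-[(triisopropylsilyl)oxy]benzoate, via Z boron enolate 21 (not isolated)
Conditions: (−)-Ipc2BOTf (1.3 equiv), iPr2NEt, CH2Cl2, −78 °C; acrolein, −78 → −20 °C; MeOH, pH 7 buffer, H2O2, 0 °C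
Reagents that add atoms: none
Why: Paterson-type syn aldol: the boron triflate and hindered amine should enolise the ketone toward the more acidic allylic methylene (C7) as the Z enolate, a chair Zimmerman–Traxler transition state then gives the 6,7-syn adduct (which becomes cis on the ring), and the isopinocampheyl ligands select the aldehyde face so that both new centres are R.

Step 12
Reactants: 22 methyl 3-{(2R,3R)-5-[(3R,4R)-3-hydroxy-5-oxo-7-phenylhept-1-en-4-yl]-4-(1-methoxyethenyl)-2-[2-(triethylsilyloxy)propan-2-yl]-2,3-dihydrofuran-3-yl}-4-[(triisopropylsilyl)oxy]benzoate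
Product: 23 methyl 3-{(2R,3R,6R,7R)-6-hydroxy-4-methoxy-7-(3-phenylpropanoyl)-2-[2-(triethylsilyloxy)propan-2-yl]-2,3,6,7-tetrahydro-1-benzofuran-3-yl}-4-[(triisopropylsilyl)oxy]benzoate
Conditions: second-generation Grubbs catalyst (H2IMes)(PCy3)Cl2Ru=CHPh (10 mol%), 1,4-benzoquinone (20 mol%), CH2Cl2 (0.005 M), 40 °C
Reagents that add atoms: none
Why: Ring-closing metathesis of a monosubstituted alkene onto a 1,1-disubstituted enol ether: the ruthenium carbene loads on the vinyl group of the allylic alcohol and closes the six-membered ring at C4=C5 with loss of ethylene, under neutral conditions that leave the stereocentres untouched, while benzoquinone suppresses hydride-induced alkene migration.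

Step 13
Reactants: 23 methyl 3-{(2R,3R,6R,7R)-6-hydroxy-4-methoxy-7-(3-phenylpropanoyl)-2-[2-(triethylsilyloxy)propan-2-yl]-2,3,6,7-tetrahydro-1-benzofuran-3-yl}-4-[(triisopropylsilyl)oxy]benzoate
Product: 24 methyl 4-hydroxy-3-[(2R,3R,6R,7R)-6-hydroxy-2-(2-hydroxypropan-2-yl)-4-methoxy-7-(3-phenylpropanoyl)-2,3,6,7-tetrahydro-1-benzofuran-3-yl]benzoate
Conditions: Bu4NF/AcOH (1:1, 4 equiv), THF, 0 → 25 °C
Reagents that add atoms: none
Why: Fluoride desilylation of the aryl TIPS ether (fast) and the tertiary triethylsilyl ether (slower); the acetic acid buffer keeps the medium near neutral so that the β-hydroxy ketone and the dienol ether are not exposed to base or strong acid.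

**Compound list**

1 | 5-bromo-2-hydroxybenzaldehyde | O=Cc1cc(Br)ccc1O | starting material
2 | 5-bromo-2-[(triisopropylsilyl)oxy]benzaldehyde | O=Cc1cc(Br)ccc1O[Si](C(C)C)(C(C)C)C(C)C | intermediate
3 | methyl acetoacetate | COC(=O)CC(C)=O | starting material
4 | methyl (2Z)-2-acetyl-3-{5-bromo-2-[(triisopropylsilyl)oxy]phenyl}prop-2-enoate | COC(=O)/C(C(C)=O)=C\c1cc(Br)ccc1O[Si](C(C)C)(C(C)C)C(C)C | intermediate
5 | methyl bromoacetate | COC(=O)CBr | starting material
6 | dimethyl (2R,3R)-3-{5-bromo-2-[(triisopropylsilyl)oxy]phenyl}-5-methyl-2,3-dihydrofuran-2,4-dicarboxylate (trans) | Brc1ccc(O[Si](C(C)C)(C(C)C)C(C)C)c([C@@H]2C(C(=O)OC)=C(C)O[C@H]2C(=O)OC)c1 | intermediate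
7 | methyl (4R,5R)-5-acetyl-4-{5-bromo-2-[(triisopropylsilyl)oxy]phenyl}-2-methyl-4,5-dihydrofuran-3-carboxylate | Brc1ccc(O[Si](C(C)C)(C(C)C)C(C)C)c([C@@H]2C(C(=O)OC)=C(C)O[C@H]2C(C)=O)c1 | intermediate
8 | methyl (4R,5R)-4-{5-bromo-2-[(triisopropylsilyl)oxy]phenyl}-5-(2-hydroxypropan-2-yl)-2-methyl-4,5-dihydrofuran-3-carboxylate | Brc1ccc(O[Si](C(C)C)(C(C)C)C(C)C)c([C@@H]2C(C(=O)OC)=C(C)O[C@H]2C(C)(C)O)c1 | intermediate
9 | 3-phenylpropanoyl chloride | O=C(Cl)CCc1ccccc1 | starting material
10 | N,O-dimethylhydroxylamine hydrochloride | CNOC.Cl | starting material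
11 | N-methoxy-N-methyl-3-phenylpropanamide | CON(C)C(=O)CCc1ccccc1 | intermediate
12 | dilithium salt of 8 (tertiary alkoxide; ester dienolate with exocyclic CH2= at the former methyl carbon) | [Li+].[Li+].Brc1ccc(O[Si](C(C)C)(C(C)C)C(C)C)c([C@@H]2C(=C([O-])OC)C(=C)O[C@H]2C(C)(C)[O-])c1 | intermediate
13 | dilithium salt of the N-methoxy-N-methyl hemiaminal from addition of 12 to 11 | [Li+].[Li+].Brc1ccc(O[Si](C(C)C)(C(C)C)C(C)C)c([C@@H]2C(C(=O)OC)=C(CC([O-])(CCc3ccccc3)N(C)OC)O[C@H]2C(C)(C)[O-])c1 | intermediate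
14 | methyl (4R,5R)-4-{5-bromo-2-[(triisopropylsilyl)oxy]phenyl}-5-(2-hydroxypropan-2-yl)-2-(2-oxo-4-phenylbutyl)-4,5-dihydrofuran-3-carboxylate | Brc1ccc(O[Si](C(C)C)(C(C)C)C(C)C)c([C@@H]2C(C(=O)OC)=C(CC(=O)CCc3ccccc3)O[C@H]2C(C)(C)O)c1 | intermediate
15 | methyl (4R,5R)-4-{5-bromo-2-[(triisopropylsilyl)oxy]phenyl}-2-[4-phenyl-2-(triethylsilyloxy)but-1-en-1-yl]-5-[2-(triethylsilyloxy)propan-2-yl]-4,5-dihydrofuran-3-carboxylate (enol ether geometry not defined) | Brc1ccc(O[Si](C(C)C)(C(C)C)C(C)C)c([C@@H]2C(C(=O)OC)=C(C=C(CCc3ccccc3)O[Si](CC)(CC)CC)O[C@H]2C(C)(C)O[Si](CC)(CC)CC)c1 | intermediate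
16 | (2R,3R)-3-{5-bromo-2-[(triisopropylsilyl)oxy]phenyl}-4-(1-methoxyethenyl)-5-[4-phenyl-2-(triethylsilyloxy)but-1-en-1-yl]-2-[2-(triethylsilyloxy)propan-2-yl]-2,3-dihydrofuran | Brc1ccc(O[Si](C(C)C)(C(C)C)C(C)C)c([C@@H]2C(C(=C)OC)=C(C=C(CCc3ccccc3)O[Si](CC)(CC)CC)O[C@H]2C(C)(C)O[Si](CC)(CC)CC)c1 | intermediate
17 | aryllithium from 16 (lithium in place of bromine) | [Li]c1ccc(O[Si](C(C)C)(C(C)C)C(C)C)c([C@@H]2C(C(=C)OC)=C(C=C(CCc3ccccc3)O[Si](CC)(CC)CC)O[C@H]2C(C)(C)O[Si](CC)(CC)CC)c1 | intermediate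
18 | methyl 3-{(2R,3R)-4-(1-methoxyethenyl)-5-[4-phenyl-2-(triethylsilyloxy)but-1-en-1-yl]-2-[2-(triethylsilyloxy)propan-2-yl]-2,3-dihydrofuran-3-yl}-4-[(triisopropylsilyl)oxy]benzoate | COC(=O)c1ccc(O[Si](C(C)C)(C(C)C)C(C)C)c([C@@H]2C(C(=C)OC)=C(C=C(CCc3ccccc3)O[Si](CC)(CC)CC)O[C@H]2C(C)(C)O[Si](CC)(CC)CC)c1 | intermediate
19 | methyl 3-{(2R,3R)-4-(1-methoxyethenyl)-5-(2-oxo-4-phenylbutyl)-2-[2-(triethylsilyloxy)propan-2-yl]-2,3-dihydrofuran-3-yl}-4-[(triisopropylsilyl)oxy]benzoate | COC(=O)c1ccc(O[Si](C(C)C)(C(C)C)C(C)C)c([C@@H]2C(C(=C)OC)=C(CC(=O)CCc3ccccc3)O[C@H]2C(C)(C)O[Si](CC)(CC)CC)c1 | intermediate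
20 | acrolein | C=CC=O | starting material
21 | Z enol diisopinocampheylborinate of 19 (enolised toward the furan-bearing methylene; Ipc groups from (+)-α-pinene) | COC(=O)c1ccc(O[Si](C(C)C)(C(C)C)C(C)C)c([C@@H]2C(C(=C)OC)=C(/C=C(/CCc3ccccc3)OB([C@@H]3C[C@@H]4C[C@H]([C@H]3C)C4(C)C)[C@@H]3C[C@@H]4C[C@H]([C@H]3C)C4(C)C)O[C@H]2C(C)(C)O[Si](CC)(CC)CC)c1 | intermediate
22 | methyl 3-{(2R,3R)-5-[(3R,4R)-3-hydroxy-5-oxo-7-phenylhept-1-en-4-yl]-4-(1-methoxyethenyl)-2-[2-(triethylsilyloxy)propan-2-yl]-2,3-dihydrofuran-3-yl}-4-[(triisopropylsilyl)oxy]benzoate | COC(=O)c1ccc(O[Si](C(C)C)(C(C)C)C(C)C)c([C@@H]2C(C(=C)OC)=C(O[C@H]2C(C)(C)O[Si](CC)(CC)CC)[C@H](C(=O)CCc3ccccc3)[C@H](O)C=C)c1 | intermediate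
23 | methyl 3-{(2R,3R,6R,7R)-6-hydroxy-4-methoxy-7-(3-phenylpropanoyl)-2-[2-(triethylsilyloxy)propan-2-yl]-2,3,6,7-tetrahydro-1-benzofuran-3-yl}-4-[(triisopropylsilyl)oxy]benzoate | COC(=O)c1ccc(O[Si](C(C)C)(C(C)C)C(C)C)c([C@@H]2C3=C(O[C@H]2C(C)(C)O[Si](CC)(CC)CC)[C@H](C(=O)CCc2ccccc2)[C@H](O)C=C3OC)c1 | intermediate
24 | methyl 4-hydroxy-3-[(2R,3R,6R,7R)-6-hydroxy-2-(2-hydroxypropan-2-yl)-4-methoxy-7-(3-phenylpropanoyl)-2,3,6,7-tetrahydro-1-benzofuran-3-yl]benzoate | COC(=O)c1ccc(O)c([C@@H]2C3=C(O[C@H]2C(C)(C)O)[C@H](C(=O)CCc2ccccc2)[C@H](O)C=C3OC)c1 | target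

**Step count and risks**

Total step count: 13. Longest linear sequence: 12 steps (1 → 24 through steps 1–4 and 6–13; step 5 is a one-step branch).

Steps most likely to fail:

1. Step 11 (aldol). What may go wrong: enolisation toward the phenethyl methylene instead of C7, amine-induced migration of the C3a=C7a double bond into conjugation with the ketone before the enolate forms, or poor facial discrimination if reagent and substrate preferences oppose each other. Fallback, setting out from 18 and rejoining at 24: the regiodefined enol silane 18 is not unmasked but treated with acrolein and catalytic tris(dimethylamino)sulfonium difluorotrimethylsilicate in THF at −78 °C. This is a fluoride-catalysed aldol addition of an enol silane, syn-selective through an open transition state, with the silyl group passing to the new oxygen, and should give the C6 triethylsilyl ether of the aldol adduct F1. Ring-closing metathesis under the conditions of step 12 should then give the silylated tetrahydrobenzofuran F2, and the buffered fluoride of step 13 removes all three silyl groups to reach 24. Face selectivity then rests on the substrate alone, and the unwanted syn diastereomer would have to be separated.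

2. Step 8 (methylenation). What may go wrong: the ester carbonyl, hindered by the fully substituted C3a and made electron-rich by conjugation with O1 and the silyl dienol ether, may react more slowly than Cp2TiMe2 decays, or the product triene may not survive prolonged heating. Fallback, setting out from 8 and rejoining at 19: the C7 chain is carried at the alcohol oxidation level, so that the ester is only a β-alkoxyacrylate when it meets the titanium reagent. 8 is silylated (Et3SiOTf, 2,6-lutidine) to the tertiary triethylsilyl ether F3. Its lithium dienolate (LiN(iPr)2, THF, −78 °C) is added to 3-phenylpropanal (vinylogous aldol at the methyl carbon) and the aldolate is capped in the flask with Me3SiCl, which prevents lactonisation onto the cis ester, to give the secondary trimethylsilyl ether F4 (both carbinol epimers). Cp2TiMe2 should then give the methoxydiene F5, and t-BuLi/ClCO2Me as in step 9 the benzoate F6. K2CO3 in MeOH at 0 °C frees only the secondary alcohol F7, and Dess–Martin periodinane buffered with NaHCO3 oxidises it to ketone 19.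

3. Step 13 (final desilylation). What may go wrong: loss of water across C6–C7 (the product is one dehydration away from an aromatic benzofuran) or epimerisation at C7 during the time needed to cleave the slower tertiary silyl ether. Fallback, setting out from 22 and rejoining at 24: the order of the last two steps is reversed. 22, which cannot aromatise, is desilylated with Bu4NF/AcOH to the acyclic triol F8, and the ring is then closed with the same ruthenium catalyst, which tolerates free phenols and alcohols, so that 24 is formed under neutral conditions and only needs chromatography.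

Further compounds
F1 | step 11 | methyl 3-{(2R,3R)-4-(1-methoxyethenyl)-5-[(3R,4R)-5-oxo-7-phenyl-3-(triethylsilyloxy)hept-1-en-4-yl]-2-[2-(triethylsilyloxy)propan-2-yl]-2,3-dihydrofuran-3-yl}-4-[(triisopropylsilyl)oxy]benzoate | COC(=O)c1ccc(O[Si](C(C)C)(C(C)C)C(C)C)c([C@@H]2C(C(=C)OC)=C(O[C@H]2C(C)(C)O[Si](CC)(CC)CC)[C@H](C(=O)CCc3ccccc3)[C@H](O[Si](CC)(CC)CC)C=C)c1
F2 | step 11 | methyl 3-{(2R,3R,6R,7R)-4-methoxy-7-(3-phenylpropanoyl)-6-(triethylsilyloxy)-2-[2-(triethylsilyloxy)propan-2-yl]-2,3,6,7-tetrahydro-1-benzofuran-3-yl}-4-[(triisopropylsilyl)oxy]benzoate | COC(=O)c1ccc(O[Si](C(C)C)(C(C)C)C(C)C)c([C@@H]2C3=C(O[C@H]2C(C)(C)O[Si](CC)(CC)CC)[C@H](C(=O)CCc2ccccc2)[C@H](O[Si](CC)(CC)CC)C=C3OC)c1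
F3 | step 8 | methyl (4R,5R)-4-{5-bromo-2-[(triisopropylsilyl)oxy]phenyl}-2-methyl-5-[2-(triethylsilyloxy)propan-2-yl]-4,5-dihydrofuran-3-carboxylate | Brc1ccc(O[Si](C(C)C)(C(C)C)C(C)C)c([C@@H]2C(C(=O)OC)=C(C)O[C@H]2C(C)(C)O[Si](CC)(CC)CC)c1
F4 | step 8 | methyl (4R,5R)-4-{5-bromo-2-[(triisopropylsilyl)oxy]phenyl}-2-[4-phenyl-2-(trimethylsilyloxy)butyl]-5-[2-(triethylsilyloxy)propan-2-yl]-4,5-dihydrofuran-3-carboxylate | Brc1ccc(O[Si](C(C)C)(C(C)C)C(C)C)c([C@@H]2C(C(=O)OC)=C(CC(CCc3ccccc3)O[Si](C)(C)C)O[C@H]2C(C)(C)O[Si](CC)(CC)CC)c1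
F5 | step 8 | (2R,3R)-3-{5-bromo-2-[(triisopropylsilyl)oxy]phenyl}-4-(1-methoxyethenyl)-5-[4-phenyl-2-(trimethylsilyloxy)butyl]-2-[2-(triethylsilyloxy)propan-2-yl]-2,3-dihydrofuran | Brc1ccc(O[Si](C(C)C)(C(C)C)C(C)C)c([C@@H]2C(C(=C)OC)=C(CC(CCc3ccccc3)O[Si](C)(C)C)O[C@H]2C(C)(C)O[Si](CC)(CC)CC)c1
F6 | step 8 | methyl 3-{(2R,3R)-4-(1-methoxyethenyl)-5-[4-phenyl-2-(trimethylsilyloxy)butyl]-2-[2-(triethylsilyloxy)propan-2-yl]-2,3-dihydrofuran-3-yl}-4-[(triisopropylsilyl)oxy]benzoate | COC(=O)c1ccc(O[Si](C(C)C)(C(C)C)C(C)C)c([C@@H]2C(C(=C)OC)=C(CC(CCc3ccccc3)O[Si](C)(C)C)O[C@H]2C(C)(C)O[Si](CC)(CC)CC)c1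
F7 | step 8 | methyl 3-{(2R,3R)-5-(2-hydroxy-4-phenylbutyl)-4-(1-methoxyethenyl)-2-[2-(triethylsilyloxy)propan-2-yl]-2,3-dihydrofuran-3-yl}-4-[(triisopropylsilyl)oxy]benzoate | COC(=O)c1ccc(O[Si](C(C)C)(C(C)C)C(C)C)c([C@@H]2C(C(=C)OC)=C(CC(O)CCc3ccccc3)O[C@H]2C(C)(C)O[Si](CC)(CC)CC)c1
F8 | step 13 | methyl 4-hydroxy-3-{(2R,3R)-5-[(3R,4R)-3-hydroxy-5-oxo-7-phenylhept-1-en-4-yl]-2-(2-hydroxypropan-2-yl)-4-(1-methoxyethenyl)-2,3-dihydrofuran-3-yl}benzoate | COC(=O)c1ccc(O)c([C@@H]2C(C(=C)OC)=C(O[C@H]2C(C)(C)O)[C@H](C(=O)CCc3ccccc3)[C@H](O)C=C)c1
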